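The retrosynthesis cuts the two prenyl C=C bonds first (back to allyl, cross-metathesis), then the two ring A aryl–CH2 bonds at C3 and C5 (back to allyl ethers on O2 and O4, double aromatic Claisen), then the lactone C(=O)–O bond and the diaryl ether C–O bond on the ring A side.
Enabling feature: ring A is hexasubstituted, its two identical C5 chains sit on C3 and C5 on either side of the C4 hydroxyl, each of these carbons is ortho or para to the C2 and C4 hydroxyls, and C1 (lactone carbonyl) and C6 (ether bridge) are blocked.
Forward order: the chromene ring is built first on 2,4,5-trihydroxybenzaldehyde (propargyl ether rearrangement), an Ullmann coupling with a ring A bromo acid makes the diaryl ether, a Dakin oxidation turns the formyl carbon into the ester oxygen, and the seven-membered lactone is closed last.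
Only then are the allyl groups moved from oxygen to carbon and extended to prenyl.
Stereochemistry: the target has no stereocentre and no double bond with E/Z isomers (each prenyl alkene carries two identical methyl groups, the chromene alkene is cis within its ring), so nothing has to be set.

Key step: step 11

Assumption: 1, 2, 7, 9 and 20 are bought; ring A is numbered from the carbon bearing the lactone carbonyl (C1), ring B by 2H-chromene numbering (O1, C2 with two methyl groups, C5 ester oxygen, C6 ether oxygen, C8 hydroxyl).

Step 1
Reactants: 1 5-bromobenzene-1,3-diol; 2 allyl bromide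
Product: 3 1-bromo-3,5-bis(allyloxy)benzene
Conditions: allyl bromide (2.5 equiv), K2CO3 (3 equiv), acetone, reflux
Reagents that add atoms: allyl bromide (second equivalent of 2) C=CCBr
Why: Twofold Williamson ether synthesis, in which each of the two phenoxides of 1 is O-allylated by one equivalent of the primary allylic bromide under carbonate in acetone, conditions that favour O- over C-alkylation of a resorcinol.

Step 2
Reactants: 3 1-bromo-3,5-bis(allyloxy)benzene
Product: 5 2-bromo-4,6-bis(allyloxy)benzaldehyde, via iminium chloride 4 (not isolated)
Conditions: POCl3, DMF, 0 → 80 °C; then ice water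
Reagents that add atoms: N,N-dimethylformamide CN(C)C=O; water O
Why: Vilsmeier–Haack formylation, in which the chloroiminium electrophile should attack the carbon para to one allyloxy group and ortho to the other (next to bromine) rather than the more crowded carbon between the two ethers, as known for 1-bromo-3,5-dialkoxybenzenes, before water hydrolyses iminium salt 4.

Step 3
Reactants: 5 2-bromo-4,6-bis(allyloxy)benzaldehyde
Product: 6 2-bromo-4,6-bis(allyloxy)benzoic acid
Conditions: NaClO2, NaH2PO4, 30% H2O2, MeCN–H2O, 10 °C → rt
Reagents that add atoms: sodium chlorite [Na+].[O-]Cl=O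
Why: Pinnick (Lindgren) chlorite oxidation of the aldehyde to the acid under buffered conditions, with hydrogen peroxide destroying hypochlorite before it can chlorinate the allyl alkenes or the activated ring.

Step 4
Reactants: 7 2,4,5-trihydroxybenzaldehyde
Product: 8 2,5-dihydroxy-4-(methoxymethoxy)benzaldehyde
Conditions: MOMCl (1.05 equiv), K2CO3 (1.1 equiv), acetone, 0 °C → rt, Ar
Reagents that add atoms: chloromethyl methyl ether COCCl
Why: Regioselective Williamson-type O-alkylation, since with one equivalent of mild base the phenoxide forms at the C4 hydroxyl para to the formyl group (the most acidic) while the C2 hydroxyl is held in a hydrogen bond to the aldehyde, the selectivity known for 2,4- and 3,4-dihydroxybenzaldehydes.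

Step 5
Reactants: 8 2,5-dihydroxy-4-(methoxymethoxy)benzaldehyde; 9 3-chloro-3-methylbut-1-yne
Product: 10 2-hydroxy-4-(methoxymethoxy)-5-[(2-methylbut-3-yn-2-yl)oxy]benzaldehyde
Conditions: K2CO3, KI, CuI (5 mol %), acetone, 55 °C
Reagents that add atoms: none
Why: Copper-catalysed O-alkylation of a phenol by a tertiary propargylic chloride, the standard entry to aryl 1,1-dimethylpropargyl ethers, should touch only the free C5 hydroxyl because the C2 hydroxyl stays chelated to the aldehyde.

Step 6
Reactants: 10 2-hydroxy-4-(methoxymethoxy)-5-[(2-methylbut-3-yn-2-yl)oxy]benzaldehyde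
Product: 12 6-hydroxy-8-(methoxymethoxy)-2,2-dimethyl-2H-chromene-5-carbaldehyde, via allenylphenol 11 (not isolated)
Conditions: 1,2-dichlorobenzene, 170 °C, Ar
Reagents that add atoms: none
Why: Thermal aryl propargyl ether Claisen rearrangement to the only open ortho carbon (the other bears the acetal ether) gives allenylphenol 11 after tautomerisation, which closes to the 2,2-dimethyl-2H-chromene by a 1,5-hydrogen shift and oxa-6π electrocyclisation, the classical chromene synthesis.

Step 7
Reactants: 12 6-hydroxy-8-(methoxymethoxy)-2,2-dimethyl-2H-chromene-5-carbaldehyde; 6 2-bromo-4,6-bis(allyloxy)benzoic acid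
Product: 13 2,4-bis(allyloxy)-6-{[5-formyl-8-(methoxymethoxy)-2,2-dimethyl-2H-chromen-6-yl]oxy}benzoic acid
Conditions: CuI (20 mol %), Cs2CO3 (3 equiv), DMF, 95 °C, Ar; then aq. HCl to pH 3
Reagents that add atoms: none
Why: Ullmann diaryl ether condensation of an ortho-bromobenzoic acid, in which the neighbouring carboxylate binds copper and speeds substitution of bromide by the single free phenoxide of 12 (which fixes the ether at chromene C6), while allyl ethers, aldehyde and acetal are inert to monovalent copper and carbonate at this temperature.

Step 8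
Reactants: 13 2,4-bis(allyloxy)-6-{[5-formyl-8-(methoxymethoxy)-2,2-dimethyl-2H-chromen-6-yl]oxy}benzoic acid
Product: 14 2,4-bis(allyloxy)-6-[(5-formyl-8-hydroxy-2,2-dimethyl-2H-chromen-6-yl)oxy]benzoic acid
Conditions: HCl (1.25 M in MeOH), THF, rt; aqueous work-up
Reagents that add atoms: none
Why: Acid-catalysed cleavage of an aryl methoxymethyl ether by acetal exchange with methanol should be fast because a para-formylphenol is a good leaving group, so the conditions stay mild enough for the chromene, the allyl ethers and the electron-rich benzoic acid.

Step 9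
Reactants: 14 2,4-bis(allyloxy)-6-[(5-formyl-8-hydroxy-2,2-dimethyl-2H-chromen-6-yl)oxy]benzoic acid
Product: 16 2,4-bis(allyloxy)-6-[(5,8-dihydroxy-2,2-dimethyl-2H-chromen-6-yl)oxy]benzoic acid, via aryl formate 15 (not isolated)
Conditions: 30% H2O2 (1.5 equiv), aq. NaOH (3.5 equiv), THF–H2O, 0 °C → rt, Ar; then Na2S2O4, aq. HCl to pH 3
Reagents that add atoms: hydrogen peroxide OO
Why: Dakin oxidation, in which hydroperoxide anion adds to the aldehyde and the aryl group, pushed by the para phenoxide, migrates to oxygen to give formate 15 that hydroxide cleaves in the same flask, a nucleophilic oxidant that leaves the electron-rich chromene and allyl alkenes alone.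

Step 10
Reactants: 16 2,4-bis(allyloxy)-6-[(5,8-dihydroxy-2,2-dimethyl-2H-chromen-6-yl)oxy]benzoic acid
Product: 17 ring A bis(allyl ether) depsidone (lactone of 16 closed onto the chromene C5 oxygen; C8 hydroxyl free)
Conditions: EDCI·HCl, DMAP (cat.), CH2Cl2 (0.005 M), 0 °C → rt, Ar
Reagents that add atoms: none
Why: Carbodiimide lactonisation of a 2-(2-hydroxyaryloxy)benzoic acid, the usual closure of the seven-membered depsidone ring, can only engage the C5 hydroxyl next to the ether bridge because the C8 hydroxyl cannot reach the activated carboxyl within the same molecule, and high dilution suppresses intermolecular esters.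

Step 11
Reactants: 17 ring A bis(allyl ether) depsidone
Product: 19 3,5-diallyl-2,4-dihydroxy depsidone (diallyl analogue of garcinisidone E), via mono-rearranged phenol 18 (not isolated)
Conditions: N,N-diethylaniline, 200 °C, sealed tube, Ar
Reagents that add atoms: none
Why: Each aryl allyl ether undergoes a concerted suprafacial [3,3] sigmatropic shift through a chair-like six-membered transition state to an ortho-dienone that tautomerises to the phenol; an ether whose only open ortho carbon is already filled still shifts there, and the resulting 6,6-disubstituted dienone passes the allyl group on by a second [3,3] (Cope) shift to the para carbon before enolising. The closest known reaction is the thermal ortho/para aromatic Claisen rearrangement of aryl allyl ethers, including double rearrangements of 2,4-bis(allyloxy)aryl ketones and esters. No ring is closed and no stereocentre is formed; the two new bonds are C3–CH2 and C5–CH2 of ring A. The only selectivity needed is that both allyl groups end on ring A carbons, and the substrate secures it: C3 and C5 are the only unsubstituted ring A positions, C1 carries the lactone carbonyl and C6 the ether bridge, and because an unsubstituted allyl group is the same from either end, ortho and para delivery and either order of the two shifts (drawn here through 18, the C4 ether moving first to C5) give the same 3,5-diallyl-2,4-diol. Ring B carries no allyl ether, its chromene is itself formed at a similar temperature in step 6 and should survive, and the basic amine solvent under argon should suppress acid-catalysed closure of the new ortho-allylphenols to dihydrobenzofurans and oxidation of the C8 phenol.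

Step 12
Reactants: 19 3,5-diallyl-2,4-dihydroxy depsidone; 20 2-methylbut-2-ene
Product: 21 garcinisidone E
Conditions: second-generation Grubbs catalyst RuCl2(=CHPh)(PCy3)(H2IMes) (10 mol %), 2-methylbut-2-ene (large excess), CH2Cl2, 40 °C, sealed tube
Reagents that add atoms: 2-methylbut-2-ene (second equivalent of 20) CC=C(C)C
Why: Olefin cross-metathesis of the two terminal allyl groups, each with one equivalent of 2-methylbut-2-ene, exchanges each =CH2 terminus for an isopropylidene group with loss of propene, a standard allyl-to-prenyl conversion that tolerates free phenols, while the chromene double bond, cis-disubstituted in a ring and next to a quaternary carbon, is too hindered to engage.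

Compound list
1 | 5-bromobenzene-1,3-diol | Oc1cc(O)cc(Br)c1 | starting material
2 | allyl bromide | C=CCBr | starting material
3 | 1-bromo-3,5-bis(allyloxy)benzene | C=CCOc1cc(Br)cc(OCC=C)c1 | intermediate
4 | N-[2-bromo-4,6-bis(allyloxy)benzylidene]-N-methylmethanaminium chloride (not isolated) | C[N+](C)=Cc1c(Br)cc(OCC=C)cc1OCC=C.[Cl-] | intermediate
5 | 2-bromo-4,6-bis(allyloxy)benzaldehyde | O=Cc1c(Br)cc(OCC=C)cc1OCC=C | intermediate
6 | 2-bromo-4,6-bis(allyloxy)benzoic acid | OC(=O)c1c(Br)cc(OCC=C)cc1OCC=C | intermediate
7 | 2,4,5-trihydroxybenzaldehyde | O=Cc1cc(O)c(O)cc1O | starting material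
8 | 2,5-dihydroxy-4-(methoxymethoxy)benzaldehyde | COCOc1cc(O)c(C=O)cc1O | intermediate
9 | 3-chloro-3-methylbut-1-yne | CC(C)(Cl)C#C | starting material
10 | 2-hydroxy-4-(methoxymethoxy)-5-[(2-methylbut-3-yn-2-yl)oxy]benzaldehyde | COCOc1cc(O)c(C=O)cc1OC(C)(C)C#C | intermediate
11 | 3,6-dihydroxy-4-(methoxymethoxy)-2-(3-methylbuta-1,2-dien-1-yl)benzaldehyde (not isolated) | COCOc1cc(O)c(C=O)c(C=C=C(C)C)c1O | intermediate
12 | 6-hydroxy-8-(methoxymethoxy)-2,2-dimethyl-2H-chromene-5-carbaldehyde | CC1(C)C=Cc2c(C=O)c(O)cc(OCOC)c2O1 | intermediate
13 | 2,4-bis(allyloxy)-6-{[5-formyl-8-(methoxymethoxy)-2,2-dimethyl-2H-chromen-6-yl]oxy}benzoic acid | OC(=O)c1c(OCC=C)cc(OCC=C)cc1Oc1cc(OCOC)c2OC(C)(C)C=Cc2c1C=O | intermediate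
14 | 2,4-bis(allyloxy)-6-[(5-formyl-8-hydroxy-2,2-dimethyl-2H-chromen-6-yl)oxy]benzoic acid | OC(=O)c1c(OCC=C)cc(OCC=C)cc1Oc1cc(O)c2OC(C)(C)C=Cc2c1C=O | intermediate
15 | 2,4-bis(allyloxy)-6-{[5-(formyloxy)-8-hydroxy-2,2-dimethyl-2H-chromen-6-yl]oxy}benzoic acid (not isolated) | OC(=O)c1c(OCC=C)cc(OCC=C)cc1Oc1cc(O)c2OC(C)(C)C=Cc2c1OC=O | intermediate
16 | 2,4-bis(allyloxy)-6-[(5,8-dihydroxy-2,2-dimethyl-2H-chromen-6-yl)oxy]benzoic acid | OC(=O)c1c(OCC=C)cc(OCC=C)cc1Oc1cc(O)c2OC(C)(C)C=Cc2c1O | intermediate
17 | depsidone with allyl ethers on ring A O2 and O4, lactone to chromene C5 oxygen, ether bridge at chromene C6, free C8 hydroxyl | C=CCOc1cc(OCC=C)c2c(c1)Oc1cc(O)c3c(c1OC2=O)C=CC(C)(C)O3 | intermediate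
18 | mono-rearranged phenol: 17 with ring A C4 hydroxyl and C5 allyl, C2 allyl ether intact (not isolated) | Oc1cc(OCC=C)c2c(c1CC=C)Oc1cc(O)c3c(c1OC2=O)C=CC(C)(C)O3 | intermediate
19 | diallyl analogue of garcinisidone E: ring A 3,5-diallyl-2,4-dihydroxy depsidone | C=CCc1c(O)c(CC=C)c2c(c1O)C(=O)Oc1c(cc(O)c3c1C=CC(C)(C)O3)O2 | intermediate
20 | 2-methylbut-2-ene | CC=C(C)C | starting material
21 | garcinisidone E | CC(C)=CCc1c(O)c(CC=C(C)C)c2c(c1O)C(=O)Oc1c(cc(O)c3c1C=CC(C)(C)O3)O2 | target

Total step count: 12. Longest linear sequence: 9 steps (7 to 21, steps 4–12); the ring A branch (steps 1–3) joins at step 7.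

Steps most likely to fail

Step 7. The chelated, formyl-deactivated phenoxide of 12 may couple too slowly, so that protodebromination or copper-induced decarboxylation of 6 takes over. The fallback replaces the copper coupling by a Smiles rearrangement and sets out from 12. Commercial methyl 2,4,6-trihydroxybenzoate is diallylated with two equivalents of 2 (K2CO3, acetone) to methyl 2,4-bis(allyloxy)-6-hydroxybenzoate F1 and saponified (KOH, aqueous methanol, cold acidification) to 2,4-bis(allyloxy)-6-hydroxybenzoic acid F2. F2 and 12 are condensed with trifluoroacetic anhydride in toluene to the depside 5-formyl-8-(methoxymethoxy)-2,2-dimethyl-2H-chromen-6-yl 2,4-bis(allyloxy)-6-hydroxybenzoate F3. K2CO3 in DMSO should then let the ring A phenoxide attack chromene C6, which the ortho formyl group activates, with the acyl oxygen leaving as carboxylate; acidification returns the route at 13.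

Step 9. The hydroquinone that forms is very electron-rich and may be oxidised further by peroxide or air in base, giving mixtures of oxidation levels. The fallback passes through the quinone level on purpose and sets out from 14. After the Dakin reaction the crude mixture is oxidised to completion (FeCl3, aqueous THF) and the stable para-quinone 2,4-bis(allyloxy)-6-[(2,2-dimethyl-5,8-dioxo-5,8-dihydro-2H-chromen-6-yl)oxy]benzoic acid F4 is isolated and purified. Reduction with Na2S2O4 in ethyl acetate/water directly before the lactonisation returns the route at 16.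

Step 11. At 200 °C the free phenols (the C8 hydroxyl and those released by the first shift) may open the strained aryl lactone of a second molecule, or the new ortho-allylphenols may cyclise. The fallback runs the rearrangement with every phenol capped and sets out from 17. The C8 hydroxyl is acetylated (Ac2O, pyridine) to the C8 acetate of 17 F5. F5 is heated in N,N-diethylaniline containing Ac2O and NaOAc, so that each phenol set free by a shift is trapped as its acetate, giving the triacetate of 19 F6. Mild deacetylation (NH4OAc, aqueous methanol), which should spare the hindered lactone, returns the route at 19.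

Further compounds
F1 | step 7 | methyl 2,4-bis(allyloxy)-6-hydroxybenzoate | COC(=O)c1c(O)cc(OCC=C)cc1OCC=C
F2 | step 7 | 2,4-bis(allyloxy)-6-hydroxybenzoic acid | OC(=O)c1c(O)cc(OCC=C)cc1OCC=C
F3 | step 7 | 5-formyl-8-(methoxymethoxy)-2,2-dimethyl-2H-chromen-6-yl 2,4-bis(allyloxy)-6-hydroxybenzoate | O=C(Oc1cc(OCOC)c2OC(C)(C)C=Cc2c1C=O)c1c(O)cc(OCC=C)cc1OCC=C
F4 | step 9 | 2,4-bis(allyloxy)-6-[(2,2-dimethyl-5,8-dioxo-5,8-dihydro-2H-chromen-6-yl)oxy]benzoic acid | OC(=O)c1c(OCC=C)cc(OCC=C)cc1OC1=CC(=O)C2=C(C1=O)C=CC(C)(C)O2
F5 | step 11 | C8 acetate of 17 | C=CCOc1cc(OCC=C)c2c(c1)Oc1cc(OC(C)=O)c3c(c1OC2=O)C=CC(C)(C)O3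
F6 | step 11 | triacetate of 19 (acetates on ring A O2 and O4 and on chromene O8) | C=CCc1c(OC(C)=O)c(CC=C)c2c(c1OC(C)=O)C(=O)Oc1c(cc(OC(C)=O)c3c1C=CC(C)(C)O3)O2
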